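Ring A (C10, C1, C2, C3, C4, C5; eudesmane numbering) is disconnected at C3 and traced back to the cyclopentanone (C10, C1, C2, C4, C5) of a hydrindanone. A Lewis-acid-promoted trimethylsilyldiazomethane homologation inserts C3 between C2 and the C4 carbonyl and enlarges this five-membered ring to ring A in one operation. The step exploits that C3 is an unsubstituted CH between the C2 methylene and C4, the carbon that carries C15, and that C5–H lies α to the new C4 ketone, so the trans ring fusion is set by equilibration. Enol triflate formation and hydroxymethylation then turn C4=O into C3=C4 and C15. Ring B stems from (+)-dihydrocarvone.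

Key step: step 3

Remark: 1 is taken as the commercial mixture of C2 epimers (both 5R), which converge in step 1; 18 is racemic at its acetal carbon, which is lost in step 10.

Step 1
Reactants: 1 (+)-dihydrocarvone; 2 (R)-1-phenylethylamine; 3 methyl acrylate
Product: 6 methyl 3-[(1S,4R)-1-methyl-2-oxo-4-(prop-1-en-2-yl)cyclohexyl]propanoate, via ketimine 4 (not isolated), via Michael-adduct ketimine 5 (not isolated)
Conditions: p-TsOH (cat.), toluene, reflux, Dean–Stark; then 3 (excess), THF, 40 °C; then 20% aq. AcOH, rt
Reagents that add atoms: water, O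
Why: Michael addition of a chiral ketimine through its more substituted secondary enamine tautomer (deracemising alkylation, aza-ene-like transition state) should deliver the acrylate to C10 on the face away from the phenyl group of the (R)-auxiliary, which places the new chain trans to the C7 isopropenyl group (10β-methyl), and mild acid then frees the ketone and the auxiliary.

Step 2
Reactants: 6 keto ester
Product: 8 (3aS,6R,7aS)-3a-methyl-6-(prop-1-en-2-yl)octahydro-1H-inden-1-one (cis-fused hydrindanone; ring atoms C10, C1, C2, C4, C5), via methyl enol ether 7 (not isolated)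
Conditions: TiCl3, LiAlH4, Et3N, DME, reflux, slow addition of 6; then 1 M HCl, THF, rt
Reagents that add atoms: water, O
Why: Titanium-induced intramolecular ketone–ester carbonyl coupling (McMurry keto ester cyclisation) should join C5 to the ester carbon C4 as a five-membered enol ether whose hydrolysis gives the cyclopentanone, the isolated alkene being inert to low-valent titanium; the C5 configuration formed on protonation (cis fusion expected as the more stable one) is reset in step 3.

Step 3
Reactants: 8 cis-hydrindanone
Product: 11 (4aR,7R,8aR)-4a-methyl-7-(prop-1-en-2-yl)octahydronaphthalen-1(2H)-one (trans-fused decalone, ketone at C4, 5α-H), via α-silyl cis-decalone 9 (not isolated), via cis-decalone 10 (not isolated)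
Conditions: Me3SiCHN2, BF3·OEt2, CH2Cl2, −78 to −30 °C; then NaOMe (cat.), MeOH, rt to 40 °C
Reagents that add atoms: trimethylsilyldiazomethane, C[Si](C)(C)C=[N+]=[N-]
Why: BF3 activates the C4 carbonyl, the diazo carbon adds to it, and the β-oxido diazonium ion loses N2 with 1,2-shift of the antiperiplanar C2–C4 bond, so the new carbon C3 is inserted between C2 and C4 (Tiffeneau–Demjanov-type diazoalkane homologation of a cycloalkanone, the closest known reaction type). No ring is closed by cyclisation: the six-membered ring A arises from the cyclopentanone by ring enlargement through this 1,2-alkyl shift. The silyl-bearing C3 stereocentre is transient and is erased when methoxide cleaves the α-silyl ketone, and the same base should epimerise C5 through the C4 enolate to the trans-fused decalone, which is the more stable epimer (C7 substituent equatorial, as in 5α-4-oxo steroids). The step needs migration of C2 rather than C5 and a single insertion: the less substituted methylene migrates preferentially in Lewis-acid-promoted Me3SiCHN2 homologations, and the bulky α-silyl ketone formed first resists a second addition. The isolated 1,1-disubstituted alkene should not react with the diazoalkane at low temperature.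

Step 4
Reactants: 11 trans-decalone
Product: 13 2-[(2R,4aR,8aR)-4a-methyl-8-oxodecahydronaphthalen-2-yl]prop-2-enal, via allylic alcohol 12 (not isolated)
Conditions: SeO2 (cat.), t-BuOOH, CH2Cl2, rt; then MnO2, CH2Cl2, rt
Reagents that add atoms: tert-butyl hydroperoxide, CC(C)(C)OO (oxygen relayed by catalytic SeO2)
Why: Allylic oxidation by ene reaction and [2,3]-sigmatropic shift should take place at the methyl group of the isopropenyl unit (the C7 methine C–H lies near the alkene plane and is poorly aligned) at a temperature where ketone α-oxidation is slow, and MnO2 carries the primary allylic alcohol on to the α-methylene aldehyde.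

Step 5
Reactants: 13 enal
Product: 14 2-[(2R,4aR,8aR)-4a-methyl-8-oxodecahydronaphthalen-2-yl]prop-2-enoic acid
Conditions: NaClO2, NaH2PO4, 2-methyl-2-butene, t-BuOH/H2O, rt
Reagents that add atoms: sodium chlorite, [Na+].[O-]Cl=O
Why: Pinnick oxidation converts the conjugated aldehyde to the acid without touching the ketone or the alkene, 2-methyl-2-butene scavenging the hypochlorous acid.

Step 6
Reactants: 14 acid
Product: 15 methyl 2-[(2R,4aR,8aR)-4a-methyl-8-oxodecahydronaphthalen-2-yl]prop-2-enoate
Conditions: MeI, K2CO3, DMF, rt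
Reagents that add atoms: iodomethane, CI
Why: SN2 alkylation of the potassium carboxylate gives the methyl ester, carbonate being too weak a base to alkylate the ketone.

Step 7
Reactants: 15 keto ester
Product: 16 methyl 2-[(2R,4aS,8aR)-4a-methyl-8-(trifluoromethanesulfonyloxy)-1,2,3,4,4a,5,6,8a-octahydronaphthalen-2-yl]prop-2-enoate (C3=C4 enol triflate)
Conditions: KN(SiMe3)2, THF, −78 °C; then PhNTf2, −78 to 0 °C
Reagents that add atoms: N-phenylbis(trifluoromethanesulfonimide), O=S(=O)(N(c1ccccc1)S(=O)(=O)C(F)(F)F)C(F)(F)F
Why: Kinetic deprotonation by the bulky amide should occur at the C3 methylene rather than at the tertiary C5–H or the ester, and O-sulfonylation of the C3=C4 enolate fixes the alkene position while leaving C5 untouched.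

Step 8
Reactants: 16 enol triflate
Product: 17 methyl 2-[(2R,4aR,8aR)-8-(hydroxymethyl)-4a-methyl-1,2,3,4,4a,5,6,8a-octahydronaphthalen-2-yl]prop-2-enoate
Conditions: Bu3SnCH2OH, Pd(PPh3)4 (cat.), LiCl, 1,4-dioxane, 100 °C
Reagents that add atoms: (tributylstannyl)methanol, CCCC[Sn](CCCC)(CCCC)CO
Why: Stille coupling of the enol triflate with the hydroxymethyl stannane (oxidative addition to zerovalent palladium assisted by chloride) installs C15 as the free primary allylic alcohol and tolerates the ester; without added base a Heck pathway with the acrylate cannot turn over.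

Step 9
Reactants: 18 4-(tetrahydropyran-2-yloxy)benzaldehyde; 19 methyl bis(2,2,2-trifluoroethyl)phosphonoacetate
Product: 20 methyl (Z)-3-[4-(tetrahydropyran-2-yloxy)phenyl]prop-2-enoate
Conditions: KN(SiMe3)2, 18-crown-6, THF, −78 °C
Reagents that add atoms: none
Why: Still–Gennari variant of the Horner–Wadsworth–Emmons reaction, in which the electron-poor phosphonate with a dissociated potassium counter-ion eliminates fast from the kinetically formed adduct, should give the Z-cinnamate.

Step 10
Reactants: 20 Z ester
Product: 22 (Z)-3-(4-hydroxyphenyl)prop-2-enoic acid ((Z)-p-coumaric acid), via lithium carboxylate 21 (not isolated)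
Conditions: LiOH, THF/H2O, rt, dark; then 1 M HCl to pH 2, rt
Reagents that add atoms: lithium hydroxide, [Li+].[OH-]
Why: Saponification while the phenol is still masked as a base-stable acetal avoids a phenoxide-conjugated ester that could lose its Z geometry, and brief aqueous acid then cleaves the aryl tetrahydropyranyl ether.

Step 11
Reactants: 17 allylic alcohol; 22 (Z)-p-coumaric acid
Product: 23 target compound CNP0161949.2
Conditions: PPh3, DIAD, THF, 0 °C to rt, dark
Reagents that add atoms: none
Why: Mitsunobu esterification, in which the carboxylic acid (far more acidic than the phenol) protonates the betaine and its carboxylate displaces the activated primary allylic oxygen at C15 by SN2, so the acyl carbon is never activated and the Z geometry and the free phenol should be retained.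

Compound list
1 | (+)-dihydrocarvone, (2R,5R)-2-methyl-5-(prop-1-en-2-yl)cyclohexan-1-one | C=C(C)[C@@H]1CC[C@@H](C)C(=O)C1 | starting material
2 | (R)-1-phenylethylamine | C[C@@H](N)c1ccccc1 | starting material
3 | methyl acrylate | C=CC(=O)OC | starting material
4 | N-[(1R)-1-phenylethyl] ketimine of 1 (C2 epimers, in equilibrium with the secondary enamine) | C=C(C)[C@@H]1CCC(C)C(=N[C@H](C)c2ccccc2)C1 | intermediate (not isolated)
5 | N-[(1R)-1-phenylethyl] ketimine of 6 | C=C(C)[C@@H]1CC[C@@](C)(CCC(=O)OC)C(=N[C@H](C)c2ccccc2)C1 | intermediate (not isolated)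
6 | methyl 3-[(1S,4R)-1-methyl-2-oxo-4-(prop-1-en-2-yl)cyclohexyl]propanoate | C=C(C)[C@@H]1CC[C@@](C)(CCC(=O)OC)C(=O)C1 | intermediate
7 | bicyclic methyl enol ether of 8 (C4–OMe, C4=C5 double bond, 7β-isopropenyl, 10β-methyl) | C=C(C)[C@@H]1CC[C@@]2(C)CCC(OC)=C2C1 | intermediate (not isolated)
8 | (3aS,6R,7aS)-3a-methyl-6-(prop-1-en-2-yl)octahydro-1H-inden-1-one (cis-fused) | C=C(C)[C@@H]1CC[C@@]2(C)CCC(=O)[C@H]2C1 | intermediate
9 | cis-fused 3-(trimethylsilyl)-15-nor-eudesm-11-en-4-one (5β-H, C3 epimers) | C=C(C)[C@@H]1CC[C@@]2(C)CCC([Si](C)(C)C)C(=O)[C@H]2C1 | intermediate (not isolated)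
10 | (4aR,7R,8aS)-4a-methyl-7-(prop-1-en-2-yl)octahydronaphthalen-1(2H)-one (cis-fused, 5β-H) | C=C(C)[C@@H]1CC[C@@]2(C)CCCC(=O)[C@H]2C1 | intermediate (not isolated)
11 | (4aR,7R,8aR)-4a-methyl-7-(prop-1-en-2-yl)octahydronaphthalen-1(2H)-one (trans-fused, 5α-H) | C=C(C)[C@@H]1CC[C@@]2(C)CCCC(=O)[C@@H]2C1 | intermediate
12 | 2-[(2R,4aR,8aR)-4a-methyl-8-oxodecahydronaphthalen-2-yl]prop-2-en-1-ol | C=C(CO)[C@@H]1CC[C@@]2(C)CCCC(=O)[C@@H]2C1 | intermediate (not isolated)
13 | 2-[(2R,4aR,8aR)-4a-methyl-8-oxodecahydronaphthalen-2-yl]prop-2-enal | C=C(C=O)[C@@H]1CC[C@@]2(C)CCCC(=O)[C@@H]2C1 | intermediate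
14 | 2-[(2R,4aR,8aR)-4a-methyl-8-oxodecahydronaphthalen-2-yl]prop-2-enoic acid | C=C(C(=O)O)[C@@H]1CC[C@@]2(C)CCCC(=O)[C@@H]2C1 | intermediate
15 | methyl 2-[(2R,4aR,8aR)-4a-methyl-8-oxodecahydronaphthalen-2-yl]prop-2-enoate | C=C(C(=O)OC)[C@@H]1CC[C@@]2(C)CCCC(=O)[C@@H]2C1 | intermediate
16 | methyl 2-[(2R,4aS,8aR)-4a-methyl-8-(trifluoromethanesulfonyloxy)-1,2,3,4,4a,5,6,8a-octahydronaphthalen-2-yl]prop-2-enoate | C=C(C(=O)OC)[C@@H]1CC[C@@]2(C)CCC=C(OS(=O)(=O)C(F)(F)F)[C@@H]2C1 | intermediate
17 | methyl 2-[(2R,4aR,8aR)-8-(hydroxymethyl)-4a-methyl-1,2,3,4,4a,5,6,8a-octahydronaphthalen-2-yl]prop-2-enoate | C=C(C(=O)OC)[C@@H]1CC[C@@]2(C)CCC=C(CO)[C@@H]2C1 | intermediate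
18 | 4-(tetrahydropyran-2-yloxy)benzaldehyde (racemic) | O=Cc1ccc(OC2CCCCO2)cc1 | starting material
19 | methyl bis(2,2,2-trifluoroethyl)phosphonoacetate | COC(=O)CP(=O)(OCC(F)(F)F)OCC(F)(F)F | starting material
20 | methyl (Z)-3-[4-(tetrahydropyran-2-yloxy)phenyl]prop-2-enoate (racemic at the acetal carbon) | COC(=O)/C=C\c1ccc(OC2CCCCO2)cc1 | intermediate
21 | lithium (Z)-3-[4-(tetrahydropyran-2-yloxy)phenyl]prop-2-enoate | [Li+].[O-]C(=O)/C=C\c1ccc(OC2CCCCO2)cc1 | intermediate (not isolated)
22 | (Z)-3-(4-hydroxyphenyl)prop-2-enoic acid | OC(=O)/C=C\c1ccc(O)cc1 | intermediate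
23 | methyl 2-[(2R,4aR,8aR)-8-({[(2Z)-3-(4-hydroxyphenyl)prop-2-enoyl]oxy}methyl)-4a-methyl-1,2,3,4,4a,5,6,8a-octahydronaphthalen-2-yl]prop-2-enoate | C=C(C(=O)OC)[C@@H]1CC[C@@]2(C)CCC=C(COC(=O)/C=C\c3ccc(O)cc3)[C@@H]2C1 | target

Total step count: 11. Longest linear sequence: 9 steps (steps 1 to 8 and 11).

Steps most likely to fail

Step 3 (key step). Migration of the ring-fusion carbon C5 could compete with that of C2, so that the carbon is inserted on the wrong side of the carbonyl. A second insertion or incomplete epimerisation at C5 could also occur. The fallback inserts the carbon regiospecifically through a cyclopropanol fragmentation; it sets out from 8 and comes back at 11. Ketone 8 would be deprotonated with LiN(i-Pr)2 and silylated with Me3SiCl (THF, −78 °C) to give the kinetic trimethylsilyl enol ether F1, whose double bond lies between C4 and C2. Cyclopropanation of this electron-rich alkene with Et2Zn and CH2I2 would give the siloxycyclopropane F2. Oxidative opening with FeCl3 in DMF would cleave the C4–C2 bond and give the ring-enlarged β-chloro ketone F3. Dehydrochlorination with NaOAc in MeOH would give the enone F4 (C2=C3, C4 ketone). Conjugate reduction with LiBH(s-Bu)3 and equilibration with NaOMe in MeOH would return to 11.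

Step 2. Intermolecular coupling or plain reduction of the hindered ketone could outrun the five-membered ring closure on titanium. The fallback closes the ring by a ketyl–nitrile coupling; it sets out from 1 (through ketimine 4) and comes back at 8. Ketimine 4 would be alkylated with acrylonitrile in place of 3 to give the adduct ketimine F5 and, after aqueous AcOH, the keto nitrile F6. SmI2 in THF/t-BuOH would add the C5 ketyl to the nitrile carbon to give the α-hydroxy imine F7, hydrolysed on work-up to the cis-fused α-hydroxy ketone F8. Dehydration with SOCl2 and pyridine would give the enone F9 (C4 ketone, C5=C6), and reduction with Li in liquid NH3 would give 8.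

Step 4. The selenium reagent could attack the C7 methine or the α-position of the ketone instead of the side-chain methyl (poor site selectivity). The fallback uses an ene-type chlorination; it sets out from 11 and comes back at 12. Ca(OCl)2 and CO2 in CH2Cl2/H2O would give the allylic chloride F10, KOAc in DMF the allylic acetate F11, and K2CO3 in MeOH the allylic alcohol 12. Compound 12 would then be oxidised with MnO2 to 13 as in the second stage of step 4.

Further compounds
F1 | step 3 | trimethylsilyl enol ether of 8 (C4–OSiMe3, C2=C4 double bond, cis-fused) | C=C(C)[C@@H]1CC[C@@]2(C)CC=C(O[Si](C)(C)C)[C@H]2C1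
F2 | step 3 | siloxycyclopropane from F1 (CH2 bridging C2 and C4, cyclopropane stereocentres as a mixture) | C=C(C)[C@@H]1CC[C@@]2(C)CC3CC3(O[Si](C)(C)C)[C@H]2C1
F3 | step 3 | cis-fused 2-chloro-15-nor-eudesm-11-en-4-one (C2 epimers) | C=C(C)[C@@H]1CC[C@@]2(C)CC(Cl)CC(=O)[C@H]2C1
F4 | step 3 | cis-fused 15-nor-eudesma-2,11-dien-4-one | C=C(C)[C@@H]1CC[C@@]2(C)CC=CC(=O)[C@H]2C1
F5 | step 2 | N-[(1R)-1-phenylethyl] ketimine of F6 | C=C(C)[C@@H]1CC[C@@](C)(CCC#N)C(=N[C@H](C)c2ccccc2)C1
F6 | step 2 | 3-[(1S,4R)-1-methyl-2-oxo-4-(prop-1-en-2-yl)cyclohexyl]propanenitrile | C=C(C)[C@@H]1CC[C@@](C)(CCC#N)C(=O)C1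
F7 | step 2 | cis-fused α-hydroxy imine (C5–OH, C4=NH) | C=C(C)[C@@H]1CC[C@@]2(C)CCC(=N)[C@@]2(O)C1
F8 | step 2 | cis-fused 7a-hydroxy-3a-methyl-6-(prop-1-en-2-yl)octahydro-1H-inden-1-one | C=C(C)[C@@H]1CC[C@@]2(C)CCC(=O)[C@@]2(O)C1
F9 | step 2 | 3a-methyl-6-(prop-1-en-2-yl)-hexahydroinden-1-one with C5=C6 double bond (conjugated enone) | C=C(C)[C@@H]1CC[C@@]2(C)CCC(=O)C2=C1
F10 | step 4 | 12-chloro-15-nor-eudesm-11(13)-en-4-one (trans-fused) | C=C(CCl)[C@@H]1CC[C@@]2(C)CCCC(=O)[C@@H]2C1
F11 | step 4 | 12-acetoxy-15-nor-eudesm-11(13)-en-4-one (trans-fused) | C=C(COC(C)=O)[C@@H]1CC[C@@]2(C)CCCC(=O)[C@@H]2C1
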